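**Retrosynthetic overview**

- Target 15 comes from benzyl ether 14 by debenzylation. The C4–Br of ring A comes from C4–NO2 (reduction, Sandmeyer reaction), and the C1 methyl ether from the free phenol of nitrophenol 10.
- The strategy rests on this feature: in ring A the brominated C4 lies between two CH carbons (C3, C5) and para to the C1 oxygen. Ring A is therefore a five-carbon unit C3–C2–C1–C6–C5, oxygenated at its central carbon, plus one extra carbon.
- Key disconnection: C3–C4 and C4–C5. Nitromethane supplies C4 (as C–NO2) to the 3-aryloxy-5-bromo-4-pyranone 8; the pyranone C=O oxygen becomes the C1 oxygen and the ring oxygen leaves as water.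
- Pyranone 8 comes from bis-enaminone 6 of aryloxyacetone 4 (bromination of the free arm, acid closure). Ketone 4 comes from 2-(benzyloxy)-4-bromophenol 2 and chloroacetone.
- Ring order: ring B is bought with 1, the pyranone ring is closed in step 5 and recast into ring A in step 6.

Key step: step 6

Remark: the enaminone double bonds are drawn with the amino group trans to the carbonyl group. This geometry is assumed; it is erased in the ring closure of step 5.

**Route**

Step 1
Reactants: 1 2-(benzyloxy)phenol
Product: 2 2-(benzyloxy)-4-bromophenol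
Conditions: NBS (1.0 equiv), MeCN, 0 °C
Reagents that add atoms: N-bromosuccinimide, O=C1CCC(=O)N1Br
Why: Electrophilic aromatic bromination; the free hydroxyl is a stronger para director than the benzyl ether, so bromine should enter para to OH, as it does with guaiacol.

Step 2
Reactants: 2 2-(benzyloxy)-4-bromophenol; 3 chloroacetone
Product: 4 1-[2-(benzyloxy)-4-bromophenoxy]propan-2-one
Conditions: K2CO3, KI (cat.), acetone, reflux
Reagents that add atoms: none
Why: Williamson ether synthesis of the phenoxide on a primary α-chloroketone, with iodide catalysis speeding the SN2 displacement.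

Step 3
Reactants: 4 1-[2-(benzyloxy)-4-bromophenoxy]propan-2-one
Product: 6 (1Z,4E)-2-[2-(benzyloxy)-4-bromophenoxy]-1,5-bis(dimethylamino)penta-1,4-dien-3-one, via mono-enaminone 5 (not isolated)
Conditions: t-BuOCH(NMe2)2 (3 equiv), toluene, 110 °C
Reagents that add atoms: tert-butoxybis(dimethylamino)methane (Bredereck's reagent), CN(C)C(OC(C)(C)C)N(C)C
Why: Enaminone formation by condensation of an aminal ester with CH-acidic ketone positions; the aryloxy-bearing methylene should react first to give 5, and the hot excess of this reactive aminal should then also condense the less acidic methyl group.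

Step 4
Reactants: 6 (1Z,4E)-2-[2-(benzyloxy)-4-bromophenoxy]-1,5-bis(dimethylamino)penta-1,4-dien-3-one
Product: 7 (1Z,4Z)-2-[2-(benzyloxy)-4-bromophenoxy]-4-bromo-1,5-bis(dimethylamino)penta-1,4-dien-3-one
Conditions: NBS (1.0 equiv), CH2Cl2, −40 → 0 °C
Reagents that add atoms: N-bromosuccinimide, O=C1CCC(=O)N1Br
Why: Electrophilic α-bromination of an enaminone; only the CH=CH–NMe2 arm has an α-hydrogen to lose after attack of the bromine electrophile, and this vinylogous amide is far more nucleophilic than ring B.

Step 5
Reactants: 7 (1Z,4Z)-2-[2-(benzyloxy)-4-bromophenoxy]-4-bromo-1,5-bis(dimethylamino)penta-1,4-dien-3-one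
Product: 8 3-[2-(benzyloxy)-4-bromophenoxy]-5-bromo-4H-pyran-4-one
Conditions: 2 M aq HCl, THF, rt → 40 °C
Reagents that add atoms: water, O
Why: Acid hydrolysis of one vinylogous amide to the hydroxymethylene ketone, whose enol oxygen adds to the other protonated enaminone arm and expels dimethylamine (addition–elimination), the known acid cyclization of 1,5-bis(dimethylamino)penta-1,4-dien-3-ones to 4-pyranones.

Step 6
Reactants: 8 3-[2-(benzyloxy)-4-bromophenoxy]-5-bromo-4H-pyran-4-one; 9 nitromethane
Product: 10 2-[2-(benzyloxy)-4-bromophenoxy]-6-bromo-4-nitrophenol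
Conditions: MeNO2 (5 equiv) premixed with t-BuOK (3 equiv), t-BuOH–THF, 0 → 50 °C; then aq HCl
Reagents that add atoms: none
Why: In pyranone numbering (O1, C3 bearing Br, C4 carbonyl, C5 bearing the aryloxy group), the potassium nitronate adds in conjugate fashion to C2 or C6 of the vinylogous ester, the resulting 2H-pyran-4-olate opens by cleavage of the bond between O1 and the attacked carbon to a dienolate carrying an aldehyde, and the nitromethyl group, ionized again, closes on that aldehyde in an intramolecular Henry reaction; loss of water and tautomerization give the phenolate of ring A. The closest known reaction is the base-mediated conversion of 2,6-dialkyl-4-pyranones into 4-nitrophenols with nitromethane, applied here to a 2,6-unsubstituted and therefore more electrophilic pyranone. Ring A closes in a 6-exo-trig mode (nitronate carbon onto the aldehyde C=O, which lies outside the new ring), and no stereocenter is formed. No regiochemical choice arises, because the new carbon ends up bonded to both C2 and C6 whichever is attacked first, while the former carbonyl oxygen, already flanked by Br and the aryloxy group, becomes the phenol oxygen. The selectivity needed is attack at C2/C6 rather than at the vinylic C–Br or by butoxide; the polarization of the vinylogous ester, the soft preformed carbon nucleophile and the excess of base, which keeps the adduct as an enolate with C3 still sp2 so that bromide is not open to displacement, should secure it.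

Step 7
Reactants: 10 2-[2-(benzyloxy)-4-bromophenoxy]-6-bromo-4-nitrophenol
Product: 11 1-[2-(benzyloxy)-4-bromophenoxy]-3-bromo-2-methoxy-5-nitrobenzene
Conditions: MeI, K2CO3, DMF, rt
Reagents that add atoms: iodomethane, CI
Why: Williamson O-methylation; the acidic, flanked nitrophenoxide should still be alkylated by the small electrophile in a dipolar aprotic solvent.

Step 8
Reactants: 11 1-[2-(benzyloxy)-4-bromophenoxy]-3-bromo-2-methoxy-5-nitrobenzene
Product: 12 3-[2-(benzyloxy)-4-bromophenoxy]-5-bromo-4-methoxyaniline
Conditions: Fe powder, NH4Cl, EtOH–H2O, 75 °C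
Reagents that add atoms: none
Why: Béchamp-type reduction of the nitroarene by iron under near-neutral conditions, which should leave the aryl bromides and the benzyl ether untouched where catalytic hydrogenation would not.

Step 9
Reactants: 12 3-[2-(benzyloxy)-4-bromophenoxy]-5-bromo-4-methoxyaniline
Product: 14 1-[2-(benzyloxy)-4-bromophenoxy]-3,5-dibromo-2-methoxybenzene, via diazonium bromide 13 (not isolated)
Conditions: NaNO2, dilute aq HBr (3 equiv), MeCN–H2O, 0 °C; then CuBr (0.2 equiv), 0 → 40 °C
Reagents that add atoms: hydrobromic acid, Br; sodium nitrite, [Na+].[O-]N=O (supplies only the second nitrogen of intermediate 13)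
Why: Diazotization followed by Sandmeyer bromination, in which CuBr transfers an electron to the diazonium ion and the aryl radical takes bromine from the resulting CuBr2; the para methoxy group stabilizes the diazonium salt and the acid is kept dilute and cool to spare the benzyl ether.

Step 10
Reactants: 14 1-[2-(benzyloxy)-4-bromophenoxy]-3,5-dibromo-2-methoxybenzene
Product: 15 5-bromo-2-(3,5-dibromo-2-methoxyphenoxy)phenol
Conditions: BCl3 (2 equiv), pentamethylbenzene (3 equiv), CH2Cl2, −78 °C; then MeOH, H2O
Reagents that add atoms: none
Why: Lewis acid cleavage of the aryl benzyl ether with pentamethylbenzene as a non-basic trap for the benzyl cation (Friedel–Crafts capture); at −78 °C the aryl methyl ether and the aryl bromides should persist, whereas hydrogenolysis would remove bromine.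

**Compound list**

1 | 2-(benzyloxy)phenol | Oc1ccccc1OCc1ccccc1 | starting material
2 | 2-(benzyloxy)-4-bromophenol | Oc1ccc(Br)cc1OCc1ccccc1 | intermediate
3 | chloroacetone | CC(=O)CCl | starting material
4 | 1-[2-(benzyloxy)-4-bromophenoxy]propan-2-one | CC(=O)COc1ccc(Br)cc1OCc1ccccc1 | intermediate
5 | (3Z)-3-[2-(benzyloxy)-4-bromophenoxy]-4-(dimethylamino)but-3-en-2-one (mono-enaminone) | CC(=O)/C(Oc1ccc(Br)cc1OCc1ccccc1)=C/N(C)C | intermediate
6 | (1Z,4E)-2-[2-(benzyloxy)-4-bromophenoxy]-1,5-bis(dimethylamino)penta-1,4-dien-3-one | CN(C)/C=C/C(=O)/C(Oc1ccc(Br)cc1OCc1ccccc1)=C/N(C)C | intermediate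
7 | (1Z,4Z)-2-[2-(benzyloxy)-4-bromophenoxy]-4-bromo-1,5-bis(dimethylamino)penta-1,4-dien-3-one | CN(C)/C=C(Br)/C(=O)/C(Oc1ccc(Br)cc1OCc1ccccc1)=C/N(C)C | intermediate
8 | 3-[2-(benzyloxy)-4-bromophenoxy]-5-bromo-4H-pyran-4-one | O=c1c(Br)cocc1Oc1ccc(Br)cc1OCc1ccccc1 | intermediate
9 | nitromethane | C[N+](=O)[O-] | starting material
10 | 2-[2-(benzyloxy)-4-bromophenoxy]-6-bromo-4-nitrophenol | Oc1c(Br)cc([N+](=O)[O-])cc1Oc1ccc(Br)cc1OCc1ccccc1 | intermediate
11 | 1-[2-(benzyloxy)-4-bromophenoxy]-3-bromo-2-methoxy-5-nitrobenzene | COc1c(Br)cc([N+](=O)[O-])cc1Oc1ccc(Br)cc1OCc1ccccc1 | intermediate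
12 | 3-[2-(benzyloxy)-4-bromophenoxy]-5-bromo-4-methoxyaniline | COc1c(Br)cc(N)cc1Oc1ccc(Br)cc1OCc1ccccc1 | intermediate
13 | 3-[2-(benzyloxy)-4-bromophenoxy]-5-bromo-4-methoxybenzenediazonium bromide | COc1c(Br)cc([N+]#N)cc1Oc1ccc(Br)cc1OCc1ccccc1.[Br-] | intermediate
14 | 1-[2-(benzyloxy)-4-bromophenoxy]-3,5-dibromo-2-methoxybenzene | COc1c(Br)cc(Br)cc1Oc1ccc(Br)cc1OCc1ccccc1 | intermediate
15 | 5-bromo-2-(3,5-dibromo-2-methoxyphenoxy)phenol (CNP0017937.0) | COc1c(Br)cc(Br)cc1Oc1ccc(Br)cc1O | target

**Step count**

Total steps: 10. Longest linear sequence: 10 steps, from 2-(benzyloxy)phenol 1.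

**Steps most likely to fail**

1. Step 6. The conjugate adduct may be protonated at the bromine-bearing carbon and then lose bromide by intramolecular displacement (nitrocyclopropane formation), or butoxide may cleave the pyranone and the open-chain aldehyde may oligomerize. The fallback sets out from compound 6 and takes the bromine out of the ring transformation. Acid cyclization of 6 (2 M aq HCl, THF) should give 3-[2-(benzyloxy)-4-bromophenoxy]-4H-pyran-4-one F1. The same nitromethane and t-BuOK treatment, now free of any α-halide, should give 2-[2-(benzyloxy)-4-bromophenoxy]-4-nitrophenol F2. Ortho-bromination of this phenol (NBS, cat. i-Pr2NH, CH2Cl2, 0 °C) at its only free ortho position, the para position being blocked by the nitro group, comes back to the route at compound 10.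

2. Step 3. The second condensation at the methyl group may stall at the mono-enaminone, or the material may degrade on long heating. The fallback sets out from compound 4 and builds the second arm by a Claisen reaction. DMF dimethyl acetal (toluene, 90 °C) should stop cleanly at mono-enaminone 5, which is isolated. Deprotonation of its methyl group with LiN(SiMe3)2 (THF, −78 °C) and formylation with ethyl formate should give (1Z,4Z)-2-[2-(benzyloxy)-4-bromophenoxy]-1-(dimethylamino)-5-hydroxypenta-1,4-dien-3-one F3. NBS (CH2Cl2, 0 °C) should brominate the central carbon of this 1,3-dicarbonyl unit to give (1Z,4E)-2-[2-(benzyloxy)-4-bromophenoxy]-4-bromo-1-(dimethylamino)-5-hydroxypenta-1,4-dien-3-one F4. Acid (2 M aq HCl, THF) then lets the enol oxygen displace dimethylamine and comes back to the route at compound 8.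

3. Step 9. The diazonium ion may be reduced to the arene or hydrolyzed to the phenol, or the benzyl ether may be lost in acid, on a lipophilic substrate that dissolves poorly in aqueous acid. The fallback sets out from compound 12 and forms the C–Br bond through a C–B bond without aqueous acid. Deaminative borylation (t-BuONO, bis(pinacolato)diboron, MeCN, rt) should give 2-{3-[2-(benzyloxy)-4-bromophenoxy]-5-bromo-4-methoxyphenyl}-4,4,5,5-tetramethyl-1,3,2-dioxaborolane F5. Ipso-bromodeboronation with CuBr2 (3 equiv, MeOH–H2O, 80 °C) comes back to the route at compound 14.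

**Further compounds**

F1 | step 6 | 3-[2-(benzyloxy)-4-bromophenoxy]-4H-pyran-4-one | O=c1ccocc1Oc1ccc(Br)cc1OCc1ccccc1
F2 | step 6 | 2-[2-(benzyloxy)-4-bromophenoxy]-4-nitrophenol | Oc1ccc([N+](=O)[O-])cc1Oc1ccc(Br)cc1OCc1ccccc1
F3 | step 3 | (1Z,4Z)-2-[2-(benzyloxy)-4-bromophenoxy]-1-(dimethylamino)-5-hydroxypenta-1,4-dien-3-one | O/C=C\C(=O)/C(Oc1ccc(Br)cc1OCc1ccccc1)=C/N(C)C
F4 | step 3 | (1Z,4E)-2-[2-(benzyloxy)-4-bromophenoxy]-4-bromo-1-(dimethylamino)-5-hydroxypenta-1,4-dien-3-one | O/C=C(Br)\C(=O)/C(Oc1ccc(Br)cc1OCc1ccccc1)=C/N(C)C
F5 | step 9 | 2-{3-[2-(benzyloxy)-4-bromophenoxy]-5-bromo-4-methoxyphenyl}-4,4,5,5-tetramethyl-1,3,2-dioxaborolane | COc1c(Br)cc(B2OC(C)(C)C(C)(C)O2)cc1Oc1ccc(Br)cc1OCc1ccccc1
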